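**Retrosynthetic overview**
- The target is opened at the aryl ester C–O bond, after a final acid deprotection (two MOM ethers, one TBS ether), into a hindered phenol (3-hydroxy-5,6-bis(methoxymethoxy)-2,4-dimethylbenzaldehyde) and (3R)-3-silyloxydecanoic acid.
- The acid comes from ethyl 3-oxodecanoate by ketoreductase-catalysed asymmetric reduction, which sets the only stereocentre; the keto ester comes from octanoyl chloride and Meldrum's acid.
- In the phenol, the CHO is installed by MOM-directed ortho-lithiation/DMF, the second catechol oxygen by ortho-formylation/Dakin oxidation, and the para oxygen by Baeyer–Villiger oxidation of 4-hydroxy-3,5-dimethylbenzaldehyde, whose hindered OH stays benzyl-protected until just before esterification.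
- No ring is formed: the benzene ring is bought intact and substituted stepwise (para O, then ortho O, then CHO).

Assumption: the stereocentre in the given SMILES is (3R), and an (R)-selective ketoreductase that accepts ethyl 3-oxodecanoate is found by screening a commercial enzyme panel.

**Route**

Step 1
Reactants: 1 octanoyl chloride; 2 Meldrum's acid (2,2-dimethyl-1,3-dioxane-4,6-dione)
Product: 4 ethyl 3-oxodecanoate, via acyl Meldrum's acid 3 (not isolated)
Conditions: pyridine, CH2Cl2, 0 °C → rt; then EtOH, reflux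
Reagents that add atoms: ethanol, CCO
Why: C-acylation of Meldrum's acid followed by thermal ethanolysis (Oikawa–Yonemitsu β-keto ester synthesis) expels acetone and CO2 through an acylketene that ethanol traps.

Step 2
Reactants: 4 ethyl 3-oxodecanoate
Product: 5 ethyl (3R)-3-hydroxydecanoate
Conditions: (R)-selective ketoreductase (KRED), NADP+ (cat.), i-PrOH (15% v/v), KH2PO4/K2HPO4 buffer pH 7.0, 30 °C
Reagents that add atoms: none
Why: Enzymatic asymmetric ketone reduction, in which the ketoreductase (an NADPH-dependent alcohol dehydrogenase, oxidoreductase class) delivers hydride to the Si face of the C3 ketone to set the (3R) carbinol in >99% ee, while isopropanol recycles the cofactor and the ester is untouched.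

Step 3
Reactants: 5 ethyl (3R)-3-hydroxydecanoate
Product: 6 ethyl (3R)-3-[(tert-butyldimethylsilyl)oxy]decanoate
Conditions: TBSCl, imidazole, DMF, rt
Reagents that add atoms: tert-butyldimethylsilyl chloride (TBSCl), CC(C)(C)[Si](C)(C)Cl
Why: Imidazole-promoted silyl ether formation on an unhindered secondary alcohol masks the hydroxyl so the acid cannot self-condense later, and it does not touch the stereocentre.

Step 4
Reactants: 6 ethyl (3R)-3-[(tert-butyldimethylsilyl)oxy]decanoate
Product: 8 (3R)-3-[(tert-butyldimethylsilyl)oxy]decanoic acid, via lithium carboxylate 7 (not isolated)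
Conditions: LiOH·H2O, THF/H2O, 0 °C → rt; then 1 M HCl to pH 4, 0 °C
Reagents that add atoms: lithium hydroxide, [Li+].[OH-]
Why: Ester saponification by acyl–oxygen cleavage is mild enough at or below room temperature that the base-stable TBS ether survives and β-elimination does not compete, so the C3 configuration is retained.

Step 5
Reactants: 9 4-hydroxy-3,5-dimethylbenzaldehyde
Product: 10 4-(benzyloxy)-3,5-dimethylbenzaldehyde
Conditions: BnBr, K2CO3, DMF, 60 °C
Reagents that add atoms: benzyl bromide, BrCc1ccccc1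
Why: Williamson ether synthesis on the acidic para-formyl phenoxide caps the hindered oxygen that will later carry the ester with a group stable to peracid, base and organolithium.

Step 6
Reactants: 10 4-(benzyloxy)-3,5-dimethylbenzaldehyde
Product: 12 4-(benzyloxy)-3,5-dimethylphenol, via aryl formate 11 (not isolated)
Conditions: mCPBA, CH2Cl2, 0 °C → rt; then K2CO3 (cat.), MeOH, rt
Reagents that add atoms: meta-chloroperoxybenzoic acid (mCPBA), OOC(=O)c1cccc(Cl)c1
Why: Baeyer–Villiger oxidation of the electron-rich para-alkoxybenzaldehyde proceeds with aryl migration to the formate, which catalytic methanolysis cleaves to the phenol.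

Step 7
Reactants: 12 4-(benzyloxy)-3,5-dimethylphenol
Product: 14 3-(benzyloxy)-6-hydroxy-2,4-dimethylbenzaldehyde, via hydroxymethylphenol 13 (not isolated)
Conditions: MgCl2, Et3N, (CH2O)n, MeCN, reflux; then 1 M HCl
Reagents that add atoms: paraformaldehyde (formaldehyde), C=O
Why: Magnesium-phenoxide-directed ortho-formylation (Casnati–Skattebøl) hydroxymethylates only ortho to the OH and a second formaldehyde oxidises the benzylic alkoxide by hydride transfer, the two ortho sites being equivalent by symmetry.

Step 8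
Reactants: 14 3-(benzyloxy)-6-hydroxy-2,4-dimethylbenzaldehyde
Product: 16 4-(benzyloxy)-3,5-dimethylbenzene-1,2-diol, via aryl formate 15 (not isolated)
Conditions: 30% H2O2, NaOH, THF/H2O, 0 °C → rt, Ar; then 1 M HCl
Reagents that add atoms: hydrogen peroxide, OO
Why: Dakin oxidation of the ortho-hydroxybenzaldehyde (hydroperoxide addition, aryl migration, formate hydrolysis) replaces CHO by OH and so places the second catechol oxygen next to the first.

Step 9
Reactants: 16 4-(benzyloxy)-3,5-dimethylbenzene-1,2-diol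
Product: 17 2-(benzyloxy)-4,5-bis(methoxymethoxy)-1,3-dimethylbenzene
Conditions: NaH, MOMCl, DMF, 0 °C → rt
Reagents that add atoms: chloromethyl methyl ether (MOMCl), COCCl
Why: Irreversible deprotonation and O-alkylation (Williamson-type acetal formation) protects both catechol oxygens, including the hindered one, as MOM ethers that direct the next lithiation and fall off under mild acid at the end.

Step 10
Reactants: 17 2-(benzyloxy)-4,5-bis(methoxymethoxy)-1,3-dimethylbenzene
Product: 20 3-(benzyloxy)-5,6-bis(methoxymethoxy)-2,4-dimethylbenzaldehyde, via aryllithium 18 (not isolated), via lithium hemiaminolate 19 (not isolated)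
Conditions: n-BuLi, TMEDA, THF, −20 → 0 °C; DMF, −78 °C → rt; then H2O
Reagents that add atoms: N,N-dimethylformamide (DMF), CN(C)C=O
Why: Directed ortho-metalation puts lithium on the only ring C–H, which lies ortho to a chelating OMOM group, and formylation with DMF gives the aldehyde on aqueous collapse of the hemiaminolate.

Step 11
Reactants: 20 3-(benzyloxy)-5,6-bis(methoxymethoxy)-2,4-dimethylbenzaldehyde
Product: 21 3-hydroxy-5,6-bis(methoxymethoxy)-2,4-dimethylbenzaldehyde
Conditions: H2 (1 atm), 10% Pd/C, EtOAc, rt, stopped at full conversion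
Reagents that add atoms: none
Why: Catalytic hydrogenolysis cleaves the benzyl aryl ether much faster than it reduces the doubly ortho-substituted, electron-rich aldehyde, and the MOM acetals are inert in neutral ethyl acetate.

Step 12
Reactants: 21 3-hydroxy-5,6-bis(methoxymethoxy)-2,4-dimethylbenzaldehyde; 8 (3R)-3-[(tert-butyldimethylsilyl)oxy]decanoic acid
Product: 22 3-formyl-4,5-bis(methoxymethoxy)-2,6-dimethylphenyl (3R)-3-[(tert-butyldimethylsilyl)oxy]decanoate
Conditions: EDC·HCl, DMAP, CH2Cl2, 0 °C → rt
Reagents that add atoms: none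
Why: Steglich esterification through the acylpyridinium acylates even a 2,6-dimethyl-flanked phenol, which is the only free hydroxyl present, and leaves the β-stereocentre untouched.

Step 13
Reactants: 22 3-formyl-4,5-bis(methoxymethoxy)-2,6-dimethylphenyl (3R)-3-[(tert-butyldimethylsilyl)oxy]decanoate
Product: 23 Penicipurate A, 3-formyl-4,5-dihydroxy-2,6-dimethylphenyl (3R)-3-hydroxydecanoate
Conditions: TFA/CH2Cl2/H2O (10:10:1), 0 °C → rt; aq. NaHCO3 work-up to pH 6–7
Reagents that add atoms: none
Why: Acid-catalysed hydrolysis of the two MOM acetals and the silyl ether releases the catechol and the carbinol in one operation, while the sterically shielded aryl ester survives acidic, weakly nucleophilic conditions and the stereocentre is not involved.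

**Compound list**
1 | octanoyl chloride | CCCCCCCC(=O)Cl | starting material
2 | Meldrum's acid (2,2-dimethyl-1,3-dioxane-4,6-dione) | CC1(C)OC(=O)CC(=O)O1 | starting material
3 | 5-(1-hydroxyoctylidene)-2,2-dimethyl-1,3-dioxane-4,6-dione (acyl Meldrum's acid, enol form) | CCCCCCCC(O)=C1C(=O)OC(C)(C)OC1=O | intermediate (not isolated)
4 | ethyl 3-oxodecanoate | CCCCCCCC(=O)CC(=O)OCC | intermediate
5 | ethyl (3R)-3-hydroxydecanoate | CCCCCCC[C@@H](O)CC(=O)OCC | intermediate
6 | ethyl (3R)-3-[(tert-butyldimethylsilyl)oxy]decanoate | CCCCCCC[C@@H](O[Si](C)(C)C(C)(C)C)CC(=O)OCC | intermediate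
7 | lithium (3R)-3-[(tert-butyldimethylsilyl)oxy]decanoate | CCCCCCC[C@@H](O[Si](C)(C)C(C)(C)C)CC(=O)[O-].[Li+] | intermediate (not isolated)
8 | (3R)-3-[(tert-butyldimethylsilyl)oxy]decanoic acid | CCCCCCC[C@@H](O[Si](C)(C)C(C)(C)C)CC(=O)O | intermediate
9 | 4-hydroxy-3,5-dimethylbenzaldehyde | Cc1cc(C=O)cc(C)c1O | starting material
10 | 4-(benzyloxy)-3,5-dimethylbenzaldehyde | Cc1cc(C=O)cc(C)c1OCc1ccccc1 | intermediate
11 | 4-(benzyloxy)-3,5-dimethylphenyl formate | Cc1cc(OC=O)cc(C)c1OCc1ccccc1 | intermediate (not isolated)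
12 | 4-(benzyloxy)-3,5-dimethylphenol | Cc1cc(O)cc(C)c1OCc1ccccc1 | intermediate
13 | 4-(benzyloxy)-2-(hydroxymethyl)-3,5-dimethylphenol (present as its magnesium salt) | OCc1c(O)cc(C)c(OCc2ccccc2)c1C | intermediate (not isolated)
14 | 3-(benzyloxy)-6-hydroxy-2,4-dimethylbenzaldehyde | O=Cc1c(O)cc(C)c(OCc2ccccc2)c1C | intermediate
15 | 3-(benzyloxy)-6-hydroxy-2,4-dimethylphenyl formate | O=COc1c(O)cc(C)c(OCc2ccccc2)c1C | intermediate (not isolated)
16 | 4-(benzyloxy)-3,5-dimethylbenzene-1,2-diol | Oc1c(O)cc(C)c(OCc2ccccc2)c1C | intermediate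
17 | 2-(benzyloxy)-4,5-bis(methoxymethoxy)-1,3-dimethylbenzene | COCOc1cc(C)c(OCc2ccccc2)c(C)c1OCOC | intermediate
18 | [3-(benzyloxy)-5,6-bis(methoxymethoxy)-2,4-dimethylphenyl]lithium | [Li]c1c(C)c(OCc2ccccc2)c(C)c(OCOC)c1OCOC | intermediate (not isolated)
19 | lithium [3-(benzyloxy)-5,6-bis(methoxymethoxy)-2,4-dimethylphenyl](dimethylamino)methanolate (racemic at the transient carbinol carbon) | [Li+].[O-]C(N(C)C)c1c(C)c(OCc2ccccc2)c(C)c(OCOC)c1OCOC | intermediate (not isolated)
20 | 3-(benzyloxy)-5,6-bis(methoxymethoxy)-2,4-dimethylbenzaldehyde | O=Cc1c(C)c(OCc2ccccc2)c(C)c(OCOC)c1OCOC | intermediate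
21 | 3-hydroxy-5,6-bis(methoxymethoxy)-2,4-dimethylbenzaldehyde | O=Cc1c(C)c(O)c(C)c(OCOC)c1OCOC | intermediate
22 | 3-formyl-4,5-bis(methoxymethoxy)-2,6-dimethylphenyl (3R)-3-[(tert-butyldimethylsilyl)oxy]decanoate | CCCCCCC[C@@H](O[Si](C)(C)C(C)(C)C)CC(=O)Oc1c(C)c(OCOC)c(OCOC)c(C=O)c1C | intermediate
23 | Penicipurate A, 3-formyl-4,5-dihydroxy-2,6-dimethylphenyl (3R)-3-hydroxydecanoate | CCCCCCC[C@@H](O)CC(=O)Oc1c(C)c(O)c(O)c(C=O)c1C | target

**Step count**
Total steps: 13. Longest linear sequence: 9 steps (steps 5–13, from 9 to 23); the side-chain branch (steps 1–4) joins at step 12.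

**Three steps most likely to fail, with fallbacks**

Step 8 (Dakin oxidation). The product is a very electron-rich catechol that can over-oxidise to quinones in alkaline peroxide. The fallback sets out from 14 and comes back to the route at 17, and never frees the catechol. Compound 14 is first O-protected (MOMCl, i-Pr2NEt, CH2Cl2) to 3-(benzyloxy)-6-(methoxymethoxy)-2,4-dimethylbenzaldehyde F1. Baeyer–Villiger oxidation with mCPBA in NaHCO3-buffered CH2Cl2 gives 3-(benzyloxy)-6-(methoxymethoxy)-2,4-dimethylphenyl formate F2. K2CO3 in MeOH cleaves this to the mono-protected 3-(benzyloxy)-6-(methoxymethoxy)-2,4-dimethylphenol F3. A second MOM protection (NaH, MOMCl, DMF) then gives 17.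

Step 10 (ortho-lithiation/formylation). Deprotonation of a benzylic methyl or of the OCH2Ph group could compete with ring lithiation. The fallback sets out from 17 and comes back to the route at aryllithium 18, and fixes the site by halogen instead of by deprotonation. Electrophilic bromination of the single free ring position (NBS, MeCN, 0 °C) gives 1-(benzyloxy)-3-bromo-4,5-bis(methoxymethoxy)-2,6-dimethylbenzene F4. Bromine–lithium exchange (t-BuLi, 2 equiv, THF, −78 °C) generates 18 regiospecifically, and this is quenched with DMF exactly as in step 10.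

Step 11 (hydrogenolysis beside an aryl aldehyde). Over-reduction of CHO to CH2OH or CH3 is possible. The fallback sets out from 17 and comes back to the route at 21, and removes the benzyl group before any aldehyde exists.
- Hydrogenolysis of 17 (H2, 10% Pd/C, EtOAc) gives 3,4-bis(methoxymethoxy)-2,6-dimethylphenol F5.
- Silylation (TBSOTf, 2,6-lutidine, CH2Cl2) gives tert-butyl[3,4-bis(methoxymethoxy)-2,6-dimethylphenoxy]dimethylsilane F6.
- Ortho-lithiation (n-BuLi, TMEDA, THF) gives {3-[(tert-butyldimethylsilyl)oxy]-5,6-bis(methoxymethoxy)-2,4-dimethylphenyl}lithium F7.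
- DMF converts this into lithium {3-[(tert-butyldimethylsilyl)oxy]-5,6-bis(methoxymethoxy)-2,4-dimethylphenyl}(dimethylamino)methanolate F8, and water releases 3-[(tert-butyldimethylsilyl)oxy]-5,6-bis(methoxymethoxy)-2,4-dimethylbenzaldehyde F9.
- Desilylation with tetrabutylammonium fluoride buffered with AcOH (THF, 0 °C) gives 21.

Further compounds
F1 | step 8 | 3-(benzyloxy)-6-(methoxymethoxy)-2,4-dimethylbenzaldehyde | O=Cc1c(OCOC)cc(C)c(OCc2ccccc2)c1C
F2 | step 8 | 3-(benzyloxy)-6-(methoxymethoxy)-2,4-dimethylphenyl formate | O=COc1c(OCOC)cc(C)c(OCc2ccccc2)c1C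
F3 | step 8 | 3-(benzyloxy)-6-(methoxymethoxy)-2,4-dimethylphenol | Oc1c(OCOC)cc(C)c(OCc2ccccc2)c1C
F4 | step 10 | 1-(benzyloxy)-3-bromo-4,5-bis(methoxymethoxy)-2,6-dimethylbenzene | Brc1c(C)c(OCc2ccccc2)c(C)c(OCOC)c1OCOC
F5 | step 11 | 3,4-bis(methoxymethoxy)-2,6-dimethylphenol | COCOc1cc(C)c(O)c(C)c1OCOC
F6 | step 11 | tert-butyl[3,4-bis(methoxymethoxy)-2,6-dimethylphenoxy]dimethylsilane | COCOc1cc(C)c(O[Si](C)(C)C(C)(C)C)c(C)c1OCOC
F7 | step 11 | {3-[(tert-butyldimethylsilyl)oxy]-5,6-bis(methoxymethoxy)-2,4-dimethylphenyl}lithium | [Li]c1c(C)c(O[Si](C)(C)C(C)(C)C)c(C)c(OCOC)c1OCOC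
F8 | step 11 | lithium {3-[(tert-butyldimethylsilyl)oxy]-5,6-bis(methoxymethoxy)-2,4-dimethylphenyl}(dimethylamino)methanolate | [Li+].[O-]C(N(C)C)c1c(C)c(O[Si](C)(C)C(C)(C)C)c(C)c(OCOC)c1OCOC
F9 | step 11 | 3-[(tert-butyldimethylsilyl)oxy]-5,6-bis(methoxymethoxy)-2,4-dimethylbenzaldehyde | O=Cc1c(C)c(O[Si](C)(C)C(C)(C)C)c(C)c(OCOC)c1OCOC
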